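**Retrosynthetic overview**
1. The target comes from a diol by one double SN2 bromination (inversion at C3 and C13); the C3 carbinol comes from chelation-controlled ethynyl addition to a ring A aldehyde unmasked from a sugar side-chain diol.
2. Ring B (formed last) comes from 5-endo bromoetherification of a (Z)-homoallylic alcohol: the C12 hydroxyl closes onto C9 of the C9=C10 bromonium, so C12 sets C9 and C10.
3. The (Z)-C9=C10 alkene comes from a Wittig reaction of a bicyclic ring A lactol with a C10–C15 ylide made from (S,S)-diepoxybutane (L-threitol series, supplies C12 and C13).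
4. The ring A lactone comes from iodolactonisation/deiodination of a 2,5-cis-dihydrofuranylacetic acid, itself made by the key Ireland–Claisen [3,3] rearrangement of a furanoid glycal acetate (C7–C8 bond, C–O to C–C chirality transfer).
5. The glycal comes from D-gulono-1,4-lactone, whose furanose ring is ring A. Ring order: ring A (bought), a temporary fused lactone ring, then ring B.

Assumption: chain numbering runs C1 (alkyne CH) to C15 (ethyl CH3), ring A = C4–C7 oxolane, ring B = C9–C12 oxolane; D-gulono-1,4-lactone and 1,4-di-O-tosyl-L-threitol are taken as catalogue compounds.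

**Route**

Step 1
Reactants: 1 D-gulono-1,4-lactone
Product: 2 2,3:5,6-di-O-isopropylidene-D-gulono-1,4-lactone
Conditions: Me2C(OMe)2, acetone, TsOH (cat.), 25 °C
Reagents that add atoms: 2,2-dimethoxypropane, COC(C)(C)OC
Why: Acid-catalysed transketalisation (acetonide formation) closes a dioxolane on the cis-2,3-diol and on the 5,6-diol under thermodynamic control, so all sugar stereocentres are carried unchanged.

Step 2
Reactants: 2 2,3:5,6-di-O-isopropylidene-D-gulono-1,4-lactone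
Product: 3 2,3:5,6-di-O-isopropylidene-D-gulofuranose (anomer mixture)
Conditions: i-Bu2AlH, CH2Cl2, −78 °C; aq. KNaC4H4O6
Reagents that add atoms: none
Why: Partial hydride reduction of a lactone stops at the lactol because the tetrahedral aluminium hemiacetal is stable at −78 °C; no chain stereocentre is touched.

Step 3
Reactants: 3 2,3:5,6-di-O-isopropylidene-D-gulofuranose
Product: 5 1,4-anhydro-2-deoxy-5,6-O-isopropylidene-D-xylo-hex-1-enitol [(2R,3S)-2-[(4R)-2,2-dimethyl-1,3-dioxolan-4-yl]-2,3-dihydrofuran-3-ol], via furanosyl chloride 4 (not isolated)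
Conditions: CCl4, P(NMe2)3, THF, −78 → 0 °C; then Li, NH3(l)/THF, −78 °C; NH4Cl
Reagents that add atoms: none
Why: Appel-type chlorination of the anomeric OH followed by two-electron reductive fragmentation, in which the C1 carbanion expels the C2 oxygen (acetone is lost), gives the furanoid glycal with its 3-OH still cis to the C4 side chain.

Step 4
Reactants: 5 furanoid glycal alcohol
Product: 9 2-[(2R,5R)-5-[(4R)-2,2-dimethyl-1,3-dioxolan-4-yl]-2,5-dihydrofuran-2-yl]acetic acid, via glycal acetate 6 (not isolated), via silyl ketene acetal 7 (not isolated), via trimethylsilyl ester 8 (not isolated)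
Conditions: n-BuLi, THF, −78 °C, then AcCl; LiN(iPr)2, −78 °C, then Me3SiCl/Et3N, −78 → 25 °C; aq. NaOH, then pH 4
Reagents that add atoms: acetyl chloride, CC(Cl)=O
Why: Ireland–Claisen [3,3]-sigmatropic rearrangement of the O-silyl ketene acetal forms the C7–C8 bond suprafacially on the face from which the allylic C5–O bond leaves, i.e. cis to the C4 side chain, fixing C7 as R in a 2,5-cis-dihydrofuran.

Step 5
Reactants: 9 dihydrofuranylacetic acid
Product: 10 (3aR,5S,6S,6aS)-5-[(4R)-2,2-dimethyl-1,3-dioxolan-4-yl]-6-iodotetrahydrofuro[3,2-b]furan-2(3H)-one (cis-fused; iodine anti to the lactone oxygen)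
Conditions: [I][I] (I2), KI, NaHCO3, THF/H2O, 0 °C, dark
Reagents that add atoms: iodine, [I][I]
Why: Iodolactonisation (5-exo): the carboxylate can reach only C6 and only from the face of its own CH2 tether, so the new C6–O bond is cis to C7–C8 (C6 S) and iodine ends anti on C5.

Step 6
Reactants: 10 iodolactone
Product: 11 (3aR,5R,6aR)-5-[(4R)-2,2-dimethyl-1,3-dioxolan-4-yl]tetrahydrofuro[3,2-b]furan-2(3H)-one
Conditions: Bu3SnH, AIBN (cat.), toluene, 80 °C
Reagents that add atoms: none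
Why: Radical chain dehalogenation reduces the C5–iodine bond to C–H, turning C5 into the ring CH2 without touching any stereocentre.

Step 7
Reactants: 11 bicyclic lactone
Product: 12 (3aR,5R,6aR)-5-[(4R)-2,2-dimethyl-1,3-dioxolan-4-yl]hexahydrofuro[3,2-b]furan-2-ol (anomer mixture)
Conditions: i-Bu2AlH, CH2Cl2, −78 °C; aq. KNaC4H4O6
Reagents that add atoms: none
Why: Partial lactone reduction to the lactol, which is a masked C9 aldehyde carrying the free C6 oxygen.

Step 8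
Reactants: 13 1,4-di-O-tosyl-L-threitol
Product: 14 (2S,2'S)-2,2'-bioxirane [(S,S)-1,2:3,4-diepoxybutane]
Conditions: KOH, Et2O/H2O, 25 °C
Reagents that add atoms: none
Why: Double intramolecular Williamson etherification: each secondary alkoxide displaces the neighbouring primary tosylate, so both stereocentres are retained in the C2-symmetric bis-epoxide.

Step 9
Reactants: 14 (S,S)-diepoxybutane (used in excess)
Product: 15 (1S)-1-[(2S)-oxiran-2-yl]propan-1-ol
Conditions: MeMgBr (0.9 equiv), CuI (10 mol %), THF, −40 °C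
Reagents that add atoms: methylmagnesium bromide, C[Mg]Br
Why: CuI-catalysed SN2 opening of a terminal epoxide by MeMgBr at the CH2 end; the two epoxides are homotopic, so mono-opening gives one isomer with C13 (S) untouched and C12 kept in the second epoxide.

Step 10
Reactants: 15 epoxy alcohol
Product: 16 tert-butyldimethyl{[(1S)-1-[(2S)-oxiran-2-yl]propyl]oxy}silane
Conditions: t-BuMe2SiCl, imidazole, DMF, 0 → 25 °C
Reagents that add atoms: tert-butyldimethylsilyl chloride, CC(C)(C)[Si](C)(C)Cl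
Why: Standard O-silylation blocks the C13 oxygen so that only the C12 oxygen can later act as nucleophile.

Step 11
Reactants: 16 silyloxy epoxide
Product: 18 [(3S,4S)-4-(tert-butyldimethylsilyloxy)-3-(triethylsilyloxy)hexyl]triphenylphosphonium trifluoromethanesulfonate, via oxidophosphonium betaine 17 (not isolated)
Conditions: Ph3PCH3Br, n-BuLi, THF, 0 °C; add 16, 0 → 40 °C; then Et3SiOSO2CF3, 0 °C
Reagents that add atoms: methyltriphenylphosphonium bromide, C[P+](c1ccccc1)(c1ccccc1)c1ccccc1.[Br-]; triethylsilyl trifluoromethanesulfonate, CC[Si](CC)(CC)OS(=O)(=O)C(F)(F)F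
Why: SN2 opening of the terminal epoxide at CH2 by the ylide Ph3P=CH2 gives a γ-oxido phosphonium species that is O-silylated to the salt; C12 is not a reacting centre and stays S.

Step 12
Reactants: 12 ring A lactol; 18 phosphonium salt
Product: 21 (2R,3R,5R)-2-[(2Z,5S,6S)-6-(tert-butyldimethylsilyloxy)-5-(triethylsilyloxy)oct-2-en-1-yl]-5-[(4R)-2,2-dimethyl-1,3-dioxolan-4-yl]oxolan-3-yl acetate, via ylide 19 (not isolated), via sodium alkoxide 20 (not isolated)
Conditions: 18, NaN(SiMe3)2, THF, −78 °C; add 12 (as its sodium salt), −78 → 0 °C; then Ac2O, DMAP, 0 → 25 °C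
Reagents that add atoms: acetic anhydride, CC(=O)OC(C)=O
Why: Wittig olefination of the open hydroxy-aldehyde form of the lactol by a non-stabilised salt-free ylide gives the Z-alkene under kinetic control, and the C6 alkoxide set free is acetylated in the same flask.

Step 13
Reactants: 21 bis-silyl ether
Product: 22 (2R,3R,5R)-2-[(2Z,5S,6S)-6-(tert-butyldimethylsilyloxy)-5-hydroxyoct-2-en-1-yl]-5-[(4R)-2,2-dimethyl-1,3-dioxolan-4-yl]oxolan-3-yl acetate
Conditions: HF·pyridine, pyridine, THF, 0 °C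
Reagents that add atoms: none
Why: Selective fluoride-mediated desilylation removes the triethylsilyl ether much faster than the tert-butyldimethylsilyl ether, leaving acetate and acetonide intact and C12-OH as the only free hydroxyl.

Step 14
Reactants: 22 (Z)-homoallylic alcohol
Product: 23 (2R,3R,5R)-2-{[(2S,3S,5S)-3-bromo-5-[(1S)-1-(tert-butyldimethylsilyloxy)propyl]oxolan-2-yl]methyl}-5-[(4R)-2,2-dimethyl-1,3-dioxolan-4-yl]oxolan-3-yl acetate
Conditions: 2,4,4,6-tetrabromocyclohexa-2,5-dienone, CH2Cl2, −40 → 0 °C, dark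
Reagents that add atoms: 2,4,4,6-tetrabromocyclohexa-2,5-dienone, BrC1=CC(Br)(Br)C=C(Br)C1=O
Why: 5-endo-trig bromoetherification: anti opening of the bromonium by the C12 hydroxyl at C9 puts Br cis to the C9 arm (Z-alkene), and an envelope transition state with the C12 side chain pseudo-equatorial places Br cis to it too, giving the all-cis ring B (9S,10S).

Step 15
Reactants: 23 bromo-oxolane
Product: 24 (2R,3R,5R)-2-{[(2S,3S,5S)-3-bromo-5-[(1S)-1-hydroxypropyl]oxolan-2-yl]methyl}-5-[(1R)-1,2-dihydroxyethyl]oxolan-3-yl acetate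
Conditions: CF3CO2H/H2O/THF (2:1:2), 0 → 25 °C
Reagents that add atoms: none
Why: Aqueous acid hydrolysis removes the terminal acetonide and the silyl ether together, while the acetate and the secondary bromide survive.

Step 16
Reactants: 24 triol
Product: 25 (2R,3R,5R)-2-{[(2S,3S,5S)-3-bromo-5-[(1S)-1-hydroxypropyl]oxolan-2-yl]methyl}-5-formyloxolan-3-yl acetate
Conditions: NaIO4, THF/H2O, pH 7, 0 °C
Reagents that add atoms: none
Why: Malaprade glycol cleavage cuts the only vicinal diol and leaves the isolated C13 alcohol alone; the aldehyde is used at once so C4 does not epimerise.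

Step 17
Reactants: 25 ring A aldehyde
Product: 26 (2R,3R,5R)-2-{[(2S,3S,5S)-3-bromo-5-[(1S)-1-hydroxypropyl]oxolan-2-yl]methyl}-5-[(1R)-1-hydroxyprop-2-yn-1-yl]oxolan-3-yl acetate
Conditions: MgBr2·OEt2, CH2Cl2, −78 °C; then HC≡CMgBr (3 equiv, THF), −78 → −40 °C
Reagents that add atoms: ethynylmagnesium bromide, C#C[Mg]Br
Why: Cram-chelate-controlled Grignard addition: magnesium bridges the ring A oxygen and the carbonyl, the acetylide attacks anti to the ring CH2, giving the threo (3R) carbinol; the aldehyde outcompetes the acetate at low temperature.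

Step 18
Reactants: 26 diol
Product: 27 target, (2R,3R,5R)-2-{[(2S,3S,5S)-3-bromo-5-[(1R)-1-bromopropyl]oxolan-2-yl]methyl}-5-[(1S)-1-bromoprop-2-yn-1-yl]oxolan-3-yl acetate
Conditions: CBr4, (n-C8H17)3P, 1-methylcyclohexene, toluene, 70 °C
Reagents that add atoms: carbon tetrabromide, BrC(Br)(Br)Br
Why: Appel-type bromination through alkoxyphosphonium ions with SN2 displacement by bromide inverts both carbinols, C3 (R to S) and C13 (S to R).

**Compound list**
1 | D-gulono-1,4-lactone | OC[C@@H](O)[C@H]1[C@@H](O)[C@@H](O)C(=O)O1 | starting material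
2 | 2,3:5,6-di-O-isopropylidene-D-gulono-1,4-lactone | CC1(C)OC[C@@H](O1)[C@H]2[C@H]3OC(C)(C)O[C@H]3C(=O)O2 | intermediate
3 | 2,3:5,6-di-O-isopropylidene-D-gulofuranose (anomer mixture) | CC1(C)OC[C@@H](O1)[C@H]2[C@H]3OC(C)(C)O[C@H]3C(O)O2 | intermediate
4 | 2,3:5,6-di-O-isopropylidene-D-gulofuranosyl chloride | CC1(C)OC[C@@H](O1)[C@H]2[C@H]3OC(C)(C)O[C@H]3C(Cl)O2 | intermediate
5 | (2R,3S)-2-[(4R)-2,2-dimethyl-1,3-dioxolan-4-yl]-2,3-dihydrofuran-3-ol | CC1(C)OC[C@@H](O1)[C@H]2[C@@H](O)C=CO2 | intermediate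
6 | (2R,3S)-2-[(4R)-2,2-dimethyl-1,3-dioxolan-4-yl]-2,3-dihydrofuran-3-yl acetate | CC1(C)OC[C@@H](O1)[C@H]2[C@@H](OC(C)=O)C=CO2 | intermediate
7 | 1-(trimethylsilyloxy)ethenyl ether of 5 (O-silyl ketene acetal) | CC1(C)OC[C@@H](O1)[C@H]2[C@@H](OC(=C)O[Si](C)(C)C)C=CO2 | intermediate
8 | trimethylsilyl 2-[(2R,5R)-5-[(4R)-2,2-dimethyl-1,3-dioxolan-4-yl]-2,5-dihydrofuran-2-yl]acetate | CC1(C)OC[C@@H](O1)[C@H]2C=C[C@@H](CC(=O)O[Si](C)(C)C)O2 | intermediate
9 | 2-[(2R,5R)-5-[(4R)-2,2-dimethyl-1,3-dioxolan-4-yl]-2,5-dihydrofuran-2-yl]acetic acid | CC1(C)OC[C@@H](O1)[C@H]2C=C[C@@H](CC(=O)O)O2 | intermediate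
10 | (3aR,5S,6S,6aS)-5-[(4R)-2,2-dimethyl-1,3-dioxolan-4-yl]-6-iodotetrahydrofuro[3,2-b]furan-2(3H)-one | CC1(C)OC[C@@H](O1)[C@H]2[C@H]([I])[C@@H](OC(=O)C3)[C@@H]3O2 | intermediate
11 | (3aR,5R,6aR)-5-[(4R)-2,2-dimethyl-1,3-dioxolan-4-yl]tetrahydrofuro[3,2-b]furan-2(3H)-one | CC1(C)OC[C@@H](O1)[C@H]2C[C@@H](OC(=O)C3)[C@@H]3O2 | intermediate
12 | (3aR,5R,6aR)-5-[(4R)-2,2-dimethyl-1,3-dioxolan-4-yl]hexahydrofuro[3,2-b]furan-2-ol (anomer mixture) | CC1(C)OC[C@@H](O1)[C@H]2C[C@@H](OC(O)C3)[C@@H]3O2 | intermediate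
13 | 1,4-di-O-tosyl-L-threitol [(2S,3S)-2,3-dihydroxybutane-1,4-diyl bis(4-methylbenzenesulfonate)] | Cc1ccc(cc1)S(=O)(=O)OC[C@H](O)[C@@H](O)COS(=O)(=O)c1ccc(C)cc1 | starting material
14 | (2S,2'S)-2,2'-bioxirane | [C@H]1(CO1)[C@@H]1CO1 | intermediate
15 | (1S)-1-[(2S)-oxiran-2-yl]propan-1-ol | [C@H]1(CO1)[C@@H](O)CC | intermediate
16 | tert-butyldimethyl{[(1S)-1-[(2S)-oxiran-2-yl]propyl]oxy}silane | [C@H]1(CO1)[C@@H](O[Si](C)(C)C(C)(C)C)CC | intermediate
17 | (3S,4S)-4-(tert-butyldimethylsilyloxy)-1-(triphenylphosphonio)hexan-3-olate (betaine; closed form an oxaphospholane) | c1ccccc1[P+](c1ccccc1)(c1ccccc1)CC[C@H]([O-])[C@@H](O[Si](C)(C)C(C)(C)C)CC | intermediate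
18 | [(3S,4S)-4-(tert-butyldimethylsilyloxy)-3-(triethylsilyloxy)hexyl]triphenylphosphonium trifluoromethanesulfonate | c1ccccc1[P+](c1ccccc1)(c1ccccc1)CC[C@H](O[Si](CC)(CC)CC)[C@@H](O[Si](C)(C)C(C)(C)C)CC.[O-]S(=O)(=O)C(F)(F)F | intermediate
19 | [(3S,4S)-4-(tert-butyldimethylsilyloxy)-3-(triethylsilyloxy)hexylidene]triphenylphosphorane | c1ccccc1P(c1ccccc1)(c1ccccc1)=CC[C@H](O[Si](CC)(CC)CC)[C@@H](O[Si](C)(C)C(C)(C)C)CC | intermediate
20 | sodium (2R,3R,5R)-2-[(2Z,5S,6S)-6-(tert-butyldimethylsilyloxy)-5-(triethylsilyloxy)oct-2-en-1-yl]-5-[(4R)-2,2-dimethyl-1,3-dioxolan-4-yl]oxolan-3-olate | CC1(C)OC[C@@H](O1)[C@H]2C[C@@H]([O-])[C@@H](C/C=C\C[C@H](O[Si](CC)(CC)CC)[C@@H](O[Si](C)(C)C(C)(C)C)CC)O2.[Na+] | intermediate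
21 | (2R,3R,5R)-2-[(2Z,5S,6S)-6-(tert-butyldimethylsilyloxy)-5-(triethylsilyloxy)oct-2-en-1-yl]-5-[(4R)-2,2-dimethyl-1,3-dioxolan-4-yl]oxolan-3-yl acetate | CC1(C)OC[C@@H](O1)[C@H]2C[C@@H](OC(C)=O)[C@@H](C/C=C\C[C@H](O[Si](CC)(CC)CC)[C@@H](O[Si](C)(C)C(C)(C)C)CC)O2 | intermediate
22 | (2R,3R,5R)-2-[(2Z,5S,6S)-6-(tert-butyldimethylsilyloxy)-5-hydroxyoct-2-en-1-yl]-5-[(4R)-2,2-dimethyl-1,3-dioxolan-4-yl]oxolan-3-yl acetate | CC1(C)OC[C@@H](O1)[C@H]2C[C@@H](OC(C)=O)[C@@H](C/C=C\C[C@H](O)[C@@H](O[Si](C)(C)C(C)(C)C)CC)O2 | intermediate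
23 | (2R,3R,5R)-2-{[(2S,3S,5S)-3-bromo-5-[(1S)-1-(tert-butyldimethylsilyloxy)propyl]oxolan-2-yl]methyl}-5-[(4R)-2,2-dimethyl-1,3-dioxolan-4-yl]oxolan-3-yl acetate | CC1(C)OC[C@@H](O1)[C@H]2C[C@@H](OC(C)=O)[C@@H](C[C@@H]3O[C@H]([C@@H](O[Si](C)(C)C(C)(C)C)CC)C[C@@H]3Br)O2 | intermediate
24 | (2R,3R,5R)-2-{[(2S,3S,5S)-3-bromo-5-[(1S)-1-hydroxypropyl]oxolan-2-yl]methyl}-5-[(1R)-1,2-dihydroxyethyl]oxolan-3-yl acetate | OC[C@@H](O)[C@H]1C[C@@H](OC(C)=O)[C@@H](C[C@@H]2O[C@H]([C@@H](O)CC)C[C@@H]2Br)O1 | intermediate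
25 | (2R,3R,5R)-2-{[(2S,3S,5S)-3-bromo-5-[(1S)-1-hydroxypropyl]oxolan-2-yl]methyl}-5-formyloxolan-3-yl acetate | O=C[C@H]1C[C@@H](OC(C)=O)[C@@H](C[C@@H]2O[C@H]([C@@H](O)CC)C[C@@H]2Br)O1 | intermediate
26 | (2R,3R,5R)-2-{[(2S,3S,5S)-3-bromo-5-[(1S)-1-hydroxypropyl]oxolan-2-yl]methyl}-5-[(1R)-1-hydroxyprop-2-yn-1-yl]oxolan-3-yl acetate | C#C[C@@H](O)[C@H]1C[C@@H](OC(C)=O)[C@@H](C[C@@H]2O[C@H]([C@@H](O)CC)C[C@@H]2Br)O1 | intermediate
27 | (2R,3R,5R)-2-{[(2S,3S,5S)-3-bromo-5-[(1R)-1-bromopropyl]oxolan-2-yl]methyl}-5-[(1S)-1-bromoprop-2-yn-1-yl]oxolan-3-yl acetate (CNP0294340.1) | C#C[C@H](Br)[C@H]1C[C@@H](OC(C)=O)[C@@H](C[C@@H]2O[C@H]([C@H](Br)CC)C[C@@H]2Br)O1 | target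

**Step count**
Total step count: 18.
Longest linear sequence: 14 steps (steps 1–7, then 12–18, from compound 1). The side branch from compound 13 has 4 steps (8–11) before the union in step 12.

**Three steps most likely to fail, each with a fallback**

Step 14 (5-endo bromoetherification). The risks are attack by other oxygens on the bromonium and the wrong 2,5-relationship in ring B. The fallback builds ring B from an alkyne and brings the bromide in by inversion; it sets out from 12 (plus 16) and comes back at 23. Ohira–Bestmann homologation of 12 (dimethyl 1-diazo-2-oxopropylphosphonate, K2CO3, MeOH) gives the propargyl oxolanol F1. Et3SiOSO2CF3 and 2,6-lutidine give its triethylsilyl ether F2. The lithium acetylide of F2 (n-BuLi, then BF3·OEt2) opens epoxide 16 at CH2 to the homopropargylic alcohol F3. AuCl(PPh3)/AgOSO2CF3 (5 mol %) closes it 5-endo-dig to the 2,3-dihydrofuran F4. BH3·THF, then NaOH/H2O2, adds H to C9 and OH to C10 on the face anti to the C12 side chain, giving the 2,5-cis oxolan-3-ol F5 with the 10-OH trans to both arms. CBr4/(n-C8H17)3P inverts C10 to the all-cis bromide F6. HF·pyridine frees the C6 alcohol F7, and Ac2O/pyridine returns to 23.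

Step 17 (chelation-controlled ethynyl addition). The risks are a low threo:erythro ratio at C3 and competing attack on the acetate. The fallback sets C3 by reduction instead; it sets out from 23 and comes back at 26. H5IO6 in EtOAc cleaves the terminal acetonide directly to the silyl-protected aldehyde F8. LiC≡CSiMe3 at −78 °C gives the C3-epimeric silylalkynyl carbinols F9. Dess–Martin periodinane gives the ynone F10. LiBH(s-Bu)3 at −78 °C reduces it under Felkin–Anh control to the threo (3R) carbinol F11. Bu4NF buffered by AcOH removes both silyl groups to give 26.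

Step 18 (double bromination). The risks are participation of the ring B oxygen at C13 and SN2' or elimination at the propargylic centre when both alcohols react at 70 °C. The fallback introduces the two bromides one at a time; it sets out from 23 and comes back at 27. Bu4NF/AcOH gives the C13 alcohol F12. CBr4/(n-C8H17)3P at 70 °C gives the (13R) bromide F13 before any alkyne is present. H5IO6 in EtOAc gives the aldehyde F14. HC≡CMgBr/MgBr2·OEt2 gives the (3R) propargylic alcohol F15. CBr4/PPh3 in CH2Cl2 at 0 °C then inverts only C3 and gives the target 27.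

**Further compounds**
F1 | step 14 | (2R,3R,5R)-5-[(4R)-2,2-dimethyl-1,3-dioxolan-4-yl]-2-(prop-2-yn-1-yl)oxolan-3-ol | CC1(C)OC[C@@H](O1)[C@H]2C[C@@H](O)[C@@H](CC#C)O2
F2 | step 14 | triethylsilyl ether of F1 | CC1(C)OC[C@@H](O1)[C@H]2C[C@@H](O[Si](CC)(CC)CC)[C@@H](CC#C)O2
F3 | step 14 | (5S,6S)-6-(tert-butyldimethylsilyloxy)-1-[(2R,3R,5R)-5-[(4R)-2,2-dimethyl-1,3-dioxolan-4-yl]-3-(triethylsilyloxy)oxolan-2-yl]oct-2-yn-5-ol | CC1(C)OC[C@@H](O1)[C@H]2C[C@@H](O[Si](CC)(CC)CC)[C@@H](CC#CC[C@H](O)[C@@H](O[Si](C)(C)C(C)(C)C)CC)O2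
F4 | step 14 | 2,3-dihydrofuran from F3 (ring B enol ether, C9=C10) | CC1(C)OC[C@@H](O1)[C@H]2C[C@@H](O[Si](CC)(CC)CC)[C@@H](CC3=CC[C@H](O3)[C@@H](O[Si](C)(C)C(C)(C)C)CC)O2
F5 | step 14 | ring B (2S,3R,5S)-oxolan-3-ol (10-OH trans to both arms), C6 triethylsilyl ether | CC1(C)OC[C@@H](O1)[C@H]2C[C@@H](O[Si](CC)(CC)CC)[C@@H](C[C@@H]3O[C@H]([C@@H](O[Si](C)(C)C(C)(C)C)CC)C[C@H]3O)O2
F6 | step 14 | ring B (2S,3S,5S)-3-bromide, C6 triethylsilyl ether | CC1(C)OC[C@@H](O1)[C@H]2C[C@@H](O[Si](CC)(CC)CC)[C@@H](C[C@@H]3O[C@H]([C@@H](O[Si](C)(C)C(C)(C)C)CC)C[C@@H]3Br)O2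
F7 | step 14 | C6 alcohol corresponding to 23 | CC1(C)OC[C@@H](O1)[C@H]2C[C@@H](O)[C@@H](C[C@@H]3O[C@H]([C@@H](O[Si](C)(C)C(C)(C)C)CC)C[C@@H]3Br)O2
F8 | step 17 | ring A aldehyde keeping the C13 silyl ether | O=C[C@H]1C[C@@H](OC(C)=O)[C@@H](C[C@@H]2O[C@H]([C@@H](O[Si](C)(C)C(C)(C)C)CC)C[C@@H]2Br)O1
F9 | step 17 | 3-(trimethylsilyl)prop-2-yn-1-ol adduct, C3 epimer mixture | C[Si](C)(C)C#CC(O)[C@H]1C[C@@H](OC(C)=O)[C@@H](C[C@@H]2O[C@H]([C@@H](O[Si](C)(C)C(C)(C)C)CC)C[C@@H]2Br)O1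
F10 | step 17 | trimethylsilyl ynone | C[Si](C)(C)C#CC(=O)[C@H]1C[C@@H](OC(C)=O)[C@@H](C[C@@H]2O[C@H]([C@@H](O[Si](C)(C)C(C)(C)C)CC)C[C@@H]2Br)O1
F11 | step 17 | (3R)-threo silylalkynyl carbinol | C[Si](C)(C)C#C[C@@H](O)[C@H]1C[C@@H](OC(C)=O)[C@@H](C[C@@H]2O[C@H]([C@@H](O[Si](C)(C)C(C)(C)C)CC)C[C@@H]2Br)O1
F12 | step 18 | C13 alcohol keeping the acetonide | CC1(C)OC[C@@H](O1)[C@H]2C[C@@H](OC(C)=O)[C@@H](C[C@@H]3O[C@H]([C@@H](O)CC)C[C@@H]3Br)O2
F13 | step 18 | (13R) bromide keeping the acetonide | CC1(C)OC[C@@H](O1)[C@H]2C[C@@H](OC(C)=O)[C@@H](C[C@@H]3O[C@H]([C@H](Br)CC)C[C@@H]3Br)O2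
F14 | step 18 | dibromo ring A aldehyde | O=C[C@H]1C[C@@H](OC(C)=O)[C@@H](C[C@@H]2O[C@H]([C@H](Br)CC)C[C@@H]2Br)O1
F15 | step 18 | (3R) propargylic alcohol bearing both ring B side bromides | C#C[C@@H](O)[C@H]1C[C@@H](OC(C)=O)[C@@H](C[C@@H]2O[C@H]([C@H](Br)CC)C[C@@H]2Br)O1
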